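**Plan**

- Retrosynthesis: the four aryl methyl ethers come off last. Each 2,6-dihydroxyphenyl ketone is traced back by dehydrogenation to a 2-acylcyclohexane-1,3-dione, and the acyl C1–ring bond is cut to give a biaryl bis(nonanoic acid).
- Feature: each nonanoyl arm is cut between C6 and C7 (counted from the carbonyl carbon). C1–C6 are the six ring carbons of cyclohexane-1,3-dione (ring C2 becomes chain C6); C7–C9 plus the catechol ring are a 3-arylpropanal. The resorcinol ring is the same dione again, one dehydrogenation lower.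
- The bis-propanal goes back through propanoate and acrylate (C8–C9 by olefination) to a biaryl dialdehyde. The aryl–aryl bond is cut to 5-bromoveratraldehyde and 6-bromoveratraldehyde.
- Forward order: biaryl bond; both three-carbon arms; two diones joined at C6–C7 (key step); ring opening and deoxygenation to the C9 diacid; two more diones C-acylated and aromatised; global O-demethylation.
- No carbocycle is closed: the catechol rings come from the bromoaldehydes, the resorcinol rings from the second pair of diones.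
- Stereochemistry: the target has no stereocentre, and the biaryl axis (one ortho substituent on each ring) rotates freely, so no stereocontrol is needed.

Key step: step 6

Assumption: 5-bromoveratraldehyde 1 is purchased (it is one O-methylation from 5-bromovanillin); diones and triketones are drawn as keto tautomers although largely enolised; reagent amounts cover both arms.

**Route**

Step 1
Reactants: 1 5-bromoveratraldehyde (3-bromo-4,5-dimethoxybenzaldehyde); 2 bis(pinacolato)diboron
Product: 3 3,4-dimethoxy-5-(4,4,5,5-tetramethyl-1,3,2-dioxaborolan-2-yl)benzaldehyde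
Conditions: B2pin2, PdCl2(dppf) (3 mol %), KOAc, 1,4-dioxane, 90 °C
Reagents that add atoms: bis(pinacolato)diboron 2, CC1(C)OB(OC1(C)C)B1OC(C)(C)C(C)(C)O1
Why: Miyaura borylation, in which the aryl bromide adds oxidatively to zerovalent palladium, acetate-assisted transmetallation with B2pin2 follows, and the aldehyde is inert to the weak base KOAc.

Step 2
Reactants: 3 3,4-dimethoxy-5-(pinacolboryl)benzaldehyde; 4 6-bromoveratraldehyde (2-bromo-4,5-dimethoxybenzaldehyde)
Product: 5 2',3',4,5-tetramethoxybiphenyl-2,5'-dicarbaldehyde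
Conditions: Pd(OAc)2 (2 mol %), SPhos (4 mol %), K3PO4, toluene/H2O 10:1, 90 °C
Reagents that add atoms: none
Why: Suzuki–Miyaura coupling, in which the ortho-formyl group speeds oxidative addition of bromide 4, the bulky electron-rich SPhos ligand suits a biaryl with one ortho substituent on each ring, and both aldehydes tolerate aqueous phosphate.

Step 3
Reactants: 5 2',3',4,5-tetramethoxybiphenyl-2,5'-dicarbaldehyde; 6 triethyl phosphonoacetate (2.4 equiv)
Product: 7 diethyl (2E,2'E)-3,3'-(2',3',4,5-tetramethoxybiphenyl-2,5'-diyl)diacrylate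
Conditions: NaH, THF, 0 °C to rt
Reagents that add atoms: triethyl phosphonoacetate 6, CCOC(=O)CP(=O)(OCC)OCC
Why: A twofold Horner–Wadsworth–Emmons olefination of non-enolisable aryl aldehydes with a stabilised phosphonate anion is dependable and E-selective, and the alkene geometry is of no consequence because the next step saturates it.

Step 4
Reactants: 7 diethyl (2E,2'E)-3,3'-(2',3',4,5-tetramethoxybiphenyl-2,5'-diyl)diacrylate
Product: 8 diethyl 3,3'-(2',3',4,5-tetramethoxybiphenyl-2,5'-diyl)dipropanoate
Conditions: H2 (1 atm), 10% Pd/C, EtOAc, rt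
Reagents that add atoms: none
Why: Catalytic hydrogenation of the two conjugated alkenes over Pd/C should proceed at ambient pressure without touching the esters, the aryl ethers or the biaryl.

Step 5
Reactants: 8 diethyl 3,3'-(2',3',4,5-tetramethoxybiphenyl-2,5'-diyl)dipropanoate
Product: 9 3,3'-(2',3',4,5-tetramethoxybiphenyl-2,5'-diyl)dipropanal
Conditions: i-Bu2AlH (DIBAL-H, 2.2 equiv), CH2Cl2, −78 °C; MeOH at −78 °C, then aq. KNaC4H4O6
Reagents that add atoms: none
Why: Partial ester reduction with DIBAL-H, in which the tetrahedral aluminium hemiacetal persists at −78 °C until the cold quench, so each ester should stop at the aldehyde.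

Step 6
Reactants: 9 3,3'-(2',3',4,5-tetramethoxybiphenyl-2,5'-diyl)dipropanal; 10 cyclohexane-1,3-dione (2.2 equiv)
Product: 12 2,2'-[(2',3',4,5-tetramethoxybiphenyl-2,5'-diyl)bis(propane-3,1-diyl)]bis(cyclohexane-1,3-dione), via bis-alkylidene dione 11 (not isolated)
Conditions: Hantzsch ester (diethyl 2,6-dimethyl-1,4-dihydropyridine-3,5-dicarboxylate, 2.2 equiv), L-proline (20 mol %), CH2Cl2, 25 °C, dialdehyde added slowly
Reagents that add atoms: cyclohexane-1,3-dione 10, O=C1CCCC(=O)C1
Why: Proline condenses with each aldehyde to an iminium ion that the dione enol attacks, loss of proline leaves a 2-alkylidene-1,3-dione (Knoevenagel condensation), and this doubly activated alkene takes hydride from C4 of the Hantzsch ester at its β-carbon to give the 2-alkyl dione and the pyridine. The closest known reaction type is the organocatalytic three-component reductive alkylation of cyclic 1,3-diones with aldehydes and a Hantzsch ester, here run on both arms of a dialdehyde to form the C6–C7 bond of each future nonanoyl chain. No ring is closed and no stereocentre arises, since C2 of each dione carries two equivalent ring carbonyls and the alkylidene has no E/Z isomers. The selectivity required is mono-alkylation, so Michael addition of a second dione to the alkylidene and proline-mediated self-aldol of the enolisable aldehyde must both lose. The first is secured by the extreme electrophilicity of the alkylidene dione, which the Hantzsch ester (present from the start in slight excess) should reduce faster than a dione enol can add, and the second by the acidity of the dione, which makes it a far better partner for the iminium ion than the enamine of the aldehyde. The two arms are held apart by the biaryl and react independently, so the twofold reaction asks for nothing beyond doubled reagent amounts.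

Step 7
Reactants: 12 2,2'-[(2',3',4,5-tetramethoxybiphenyl-2,5'-diyl)bis(propane-3,1-diyl)]bis(cyclohexane-1,3-dione)
Product: 15 9,9'-(2',3',4,5-tetramethoxybiphenyl-2,5'-diyl)dinonanoic acid, via dioxo diacid 13 (not isolated), via bis-hydrazone 14 (not isolated)
Conditions: KOH, H2O, diethylene glycol, 110 °C; then N2H4·H2O, 130 °C, then 195 °C with removal of water; aq. HCl work-up
Reagents that add atoms: potassium hydroxide, [K+].[OH-]
Why: Hydroxide adds to a ring carbonyl and retro-Claisen fragmentation gives the 5-oxo carboxylate, whose ketone is then removed by Wolff–Kishner reduction in the Huang-Minlon manner, the long-established one-flask chain extension of 2-alkylcyclohexane-1,3-diones to acids six carbons longer.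

Step 8
Reactants: 15 9,9'-(2',3',4,5-tetramethoxybiphenyl-2,5'-diyl)dinonanoic acid; 10 cyclohexane-1,3-dione (2.2 equiv)
Product: 17 2,2'-[9,9'-(2',3',4,5-tetramethoxybiphenyl-2,5'-diyl)dinonanoyl]bis(cyclohexane-1,3-dione), via bis-enol ester 16 (not isolated)
Conditions: DCC (2.4 equiv), DMAP (2.4 equiv), Et3N, CH2Cl2, 0 °C to rt
Reagents that add atoms: cyclohexane-1,3-dione 10, O=C1CCCC(=O)C1
Why: Steglich-type O-acylation of the dione enol followed by DMAP-mediated O-to-C acyl migration (through the acylpyridinium ion and the dione enolate) should deliver the chelated, thermodynamically preferred 2-acyl triketone, a standard one-flask preparation of 2-acylcyclohexane-1,3-diones from carboxylic acids.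

Step 9
Reactants: 17 2,2'-[9,9'-(2',3',4,5-tetramethoxybiphenyl-2,5'-diyl)dinonanoyl]bis(cyclohexane-1,3-dione)
Product: 18 9,9'-(2',3',4,5-tetramethoxybiphenyl-2,5'-diyl)bis[1-(2,6-dihydroxyphenyl)nonan-1-one]
Conditions: Hg(OAc)2 (2.2 equiv), NaOAc, AcOH, reflux
Reagents that add atoms: none
Why: Oxidative aromatisation (dehydrogenation), in which divalent mercury mercurates the enolised ring at C4 and loss of mercury and acetic acid gives a cyclohexadienone that tautomerises to the hydrogen-bonded 2-acylresorcinol, placing the acyl group between the two hydroxyls as a Friedel–Crafts acylation of resorcinol would not.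

Step 10
Reactants: 18 9,9'-(2',3',4,5-tetramethoxybiphenyl-2,5'-diyl)bis[1-(2,6-dihydroxyphenyl)nonan-1-one]
Product: 19 9,9'-(2',3',4,5-tetrahydroxybiphenyl-2,5'-diyl)bis[1-(2,6-dihydroxyphenyl)nonan-1-one] (CNP0305015.0)
Conditions: BBr3 (10 equiv), CH2Cl2, −78 °C to rt; then H2O
Reagents that add atoms: none
Why: Lewis acid ether cleavage, in which BBr3 coordinates each aryl methyl ether and bromide removes the methyl group by SN2, conditions that the aryl ketones, the free resorcinol hydroxyls and the alkyl chains should withstand.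

**Compound list**

1 | 5-bromoveratraldehyde (3-bromo-4,5-dimethoxybenzaldehyde) | COc1cc(C=O)cc(Br)c1OC | starting material
2 | bis(pinacolato)diboron | CC1(C)OB(OC1(C)C)B1OC(C)(C)C(C)(C)O1 | starting material
3 | 3,4-dimethoxy-5-(4,4,5,5-tetramethyl-1,3,2-dioxaborolan-2-yl)benzaldehyde | COc1cc(C=O)cc(B2OC(C)(C)C(C)(C)O2)c1OC | intermediate
4 | 6-bromoveratraldehyde (2-bromo-4,5-dimethoxybenzaldehyde) | COc1cc(Br)c(C=O)cc1OC | starting material
5 | 2',3',4,5-tetramethoxybiphenyl-2,5'-dicarbaldehyde | O=Cc1cc(OC)c(OC)c(-c2cc(OC)c(OC)cc2C=O)c1 | intermediate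
6 | triethyl phosphonoacetate | CCOC(=O)CP(=O)(OCC)OCC | starting material
7 | diethyl (2E,2'E)-3,3'-(2',3',4,5-tetramethoxybiphenyl-2,5'-diyl)diacrylate | CCOC(=O)/C=C/c1cc(OC)c(OC)c(-c2cc(OC)c(OC)cc2/C=C/C(=O)OCC)c1 | intermediate
8 | diethyl 3,3'-(2',3',4,5-tetramethoxybiphenyl-2,5'-diyl)dipropanoate | CCOC(=O)CCc1cc(OC)c(OC)c(-c2cc(OC)c(OC)cc2CCC(=O)OCC)c1 | intermediate
9 | 3,3'-(2',3',4,5-tetramethoxybiphenyl-2,5'-diyl)dipropanal | O=CCCc1cc(OC)c(OC)c(-c2cc(OC)c(OC)cc2CCC=O)c1 | intermediate
10 | cyclohexane-1,3-dione | O=C1CCCC(=O)C1 | starting material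
11 | 2,2'-[(2',3',4,5-tetramethoxybiphenyl-2,5'-diyl)bis(propan-3-yl-1-ylidene)]bis(cyclohexane-1,3-dione) (bis-alkylidene dione) | O=C1CCCC(=O)C1=CCCc1cc(OC)c(OC)c(-c2cc(OC)c(OC)cc2CCC=C2C(=O)CCCC2=O)c1 | intermediate
12 | 2,2'-[(2',3',4,5-tetramethoxybiphenyl-2,5'-diyl)bis(propane-3,1-diyl)]bis(cyclohexane-1,3-dione) | O=C1CCCC(=O)C1CCCc1cc(OC)c(OC)c(-c2cc(OC)c(OC)cc2CCCC2C(=O)CCCC2=O)c1 | intermediate
13 | 9,9'-(2',3',4,5-tetramethoxybiphenyl-2,5'-diyl)bis(5-oxononanoic acid) (dioxo diacid) | OC(=O)CCCC(=O)CCCCc1cc(OC)c(OC)c(-c2cc(OC)c(OC)cc2CCCCC(=O)CCCC(=O)O)c1 | intermediate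
14 | 9,9'-(2',3',4,5-tetramethoxybiphenyl-2,5'-diyl)bis(5-hydrazinylidenenonanoic acid) (bis-hydrazone, C=N isomers) | OC(=O)CCCC(=NN)CCCCc1cc(OC)c(OC)c(-c2cc(OC)c(OC)cc2CCCCC(=NN)CCCC(=O)O)c1 | intermediate
15 | 9,9'-(2',3',4,5-tetramethoxybiphenyl-2,5'-diyl)dinonanoic acid | OC(=O)CCCCCCCCc1cc(OC)c(OC)c(-c2cc(OC)c(OC)cc2CCCCCCCCC(=O)O)c1 | intermediate
16 | bis(3-oxocyclohex-1-en-1-yl) 9,9'-(2',3',4,5-tetramethoxybiphenyl-2,5'-diyl)dinonanoate (bis-enol ester) | O=C1C=C(OC(=O)CCCCCCCCc2cc(OC)c(OC)c(-c3cc(OC)c(OC)cc3CCCCCCCCC(=O)OC3=CC(=O)CCC3)c2)CCC1 | intermediate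
17 | 2,2'-[9,9'-(2',3',4,5-tetramethoxybiphenyl-2,5'-diyl)dinonanoyl]bis(cyclohexane-1,3-dione) | O=C(CCCCCCCCc1cc(OC)c(OC)c(-c2cc(OC)c(OC)cc2CCCCCCCCC(=O)C2C(=O)CCCC2=O)c1)C1C(=O)CCCC1=O | intermediate
18 | 9,9'-(2',3',4,5-tetramethoxybiphenyl-2,5'-diyl)bis[1-(2,6-dihydroxyphenyl)nonan-1-one] | O=C(CCCCCCCCc1cc(OC)c(OC)c(-c2cc(OC)c(OC)cc2CCCCCCCCC(=O)c2c(O)cccc2O)c1)c1c(O)cccc1O | intermediate
19 | 9,9'-(2',3',4,5-tetrahydroxybiphenyl-2,5'-diyl)bis[1-(2,6-dihydroxyphenyl)nonan-1-one] (CNP0305015.0) | O=C(CCCCCCCCc1cc(O)c(O)c(-c2cc(O)c(O)cc2CCCCCCCCC(=O)c2c(O)cccc2O)c1)c1c(O)cccc1O | target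

**Step count and risks**

Total step count: 10. Longest linear sequence: 10 steps (1 to 19).

Steps most likely to fail:

Step 6. The alkylidene dione may be intercepted by a second dione (Michael addition leading to alkylidene-bridged bis-diones), or the enolisable aldehyde may self-condense under proline. Because both arms must react cleanly, such losses compound. The fallback forms the same C6–C7 bond by polar alkylation of a masked dione carbanion. It sets out from bis-propanal 9.
- NaBH4 in MeOH should give 3,3'-(2',3',4,5-tetramethoxybiphenyl-2,5'-diyl)bis(propan-1-ol) F1.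
- I2, PPh3 and imidazole in CH2Cl2 should convert it into 2,5'-bis(3-iodopropyl)-2',3',4,5-tetramethoxybiphenyl F2.
- Purchased 1,5-dimethoxycyclohexa-1,4-diene is deprotonated at C6 by t-BuLi in THF/HMPA at −78 °C to 6-lithio-1,5-dimethoxycyclohexa-1,4-diene F3.
- F3 is alkylated by F2 to give 2,5'-bis[3-(2,6-dimethoxycyclohexa-2,5-dien-1-yl)propyl]-2',3',4,5-tetramethoxybiphenyl F4.
- Dilute HCl in acetone hydrolyses the four enol ethers, and the route is rejoined at bis-dione 12.

Step 9. Electrophilic mercuration of the electron-rich tetramethoxybiaryl may compete with α-mercuration of the triketone, and one of the two rings may be left incompletely dehydrogenated. The fallback brings in the resorcinol ring as an arene and bypasses steps 8 and 9. It sets out from diacid 15.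
- MeNHOMe·HCl, EDC·HCl, HOBt and Et3N in CH2Cl2 should give 9,9'-(2',3',4,5-tetramethoxybiphenyl-2,5'-diyl)bis(N-methoxy-N-methylnonanamide) F5.
- 2,6-Dimethoxyphenyllithium F6 (from 1,3-dimethoxybenzene and n-BuLi, THF, 0 °C) adds once to each amide at −78 °C to rt, giving 9,9'-(2',3',4,5-tetramethoxybiphenyl-2,5'-diyl)bis[1-(2,6-dimethoxyphenyl)nonan-1-one] F7.
- BBr3 in CH2Cl2 cleaves all eight methyl ethers, and the route is rejoined at target 19.

Step 7. Hot KOH in glycol may strip the crowded methoxy group of ring A (flanked by a methoxy group and the aryl ring) by nucleophilic demethylation, and reduction may stall on one arm. The fallback keeps the ring opening but deoxygenates without strong base. It sets out from bis-dione 12.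
- Aqueous NaOH at 100 °C followed by acidification should give dioxo diacid 13, isolated this time.
- Ethane-1,2-dithiol and BF3·OEt2 in CH2Cl2 should give 9,9'-(2',3',4,5-tetramethoxybiphenyl-2,5'-diyl)bis[4-(1,3-dithiolan-2-ylidene-spiro)] diacid, that is the bis(1,3-dithiolane) of 13, F8.
- Raney Ni in EtOH at reflux desulfurises it, and the route is rejoined at diacid 15.

**Further compounds**

F1 | step 6 | 3,3'-(2',3',4,5-tetramethoxybiphenyl-2,5'-diyl)bis(propan-1-ol) | OCCCc1cc(OC)c(OC)c(-c2cc(OC)c(OC)cc2CCCO)c1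
F2 | step 6 | 2,5'-bis(3-iodopropyl)-2',3',4,5-tetramethoxybiphenyl | ICCCc1cc(OC)c(OC)c(-c2cc(OC)c(OC)cc2CCCI)c1
F3 | step 6 | 6-lithio-1,5-dimethoxycyclohexa-1,4-diene | [Li]C1C(OC)=CCC=C1OC
F4 | step 6 | 2,5'-bis[3-(2,6-dimethoxycyclohexa-2,5-dien-1-yl)propyl]-2',3',4,5-tetramethoxybiphenyl | COC1=CCC=C(OC)C1CCCc1cc(OC)c(OC)c(-c2cc(OC)c(OC)cc2CCCC2C(OC)=CCC=C2OC)c1
F5 | step 9 | 9,9'-(2',3',4,5-tetramethoxybiphenyl-2,5'-diyl)bis(N-methoxy-N-methylnonanamide) | CON(C)C(=O)CCCCCCCCc1cc(OC)c(OC)c(-c2cc(OC)c(OC)cc2CCCCCCCCC(=O)N(C)OC)c1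
F6 | step 9 | 2,6-dimethoxyphenyllithium | [Li]c1c(OC)cccc1OC
F7 | step 9 | 9,9'-(2',3',4,5-tetramethoxybiphenyl-2,5'-diyl)bis[1-(2,6-dimethoxyphenyl)nonan-1-one] | O=C(CCCCCCCCc1cc(OC)c(OC)c(-c2cc(OC)c(OC)cc2CCCCCCCCC(=O)c2c(OC)cccc2OC)c1)c1c(OC)cccc1OC
F8 | step 7 | bis(1,3-dithiolane) of 9,9'-(2',3',4,5-tetramethoxybiphenyl-2,5'-diyl)bis(5-oxononanoic acid) | OC(=O)CCCC1(SCCS1)CCCCc1cc(OC)c(OC)c(-c2cc(OC)c(OC)cc2CCCCC2(SCCS2)CCCC(=O)O)c1
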